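**Plan**
- Retrosynthetic cuts: first the two benzyl–O bonds and the O8–CH3 bond, then O1–C8a of the pyranone, then C2–C3 (aldol) and C4–C4a (Friedel–Crafts).
- Feature used: ring A has para oxygens on C5 and C8, with the acyl carbon C4 on C4a and a ring position (C8a) beside it. It is therefore the reduced form of a 2-acyl-5-methoxy-1,4-benzoquinone whose CH carbon next to the acyl group is C8a.
- Forward: the A-ring ketone is made from 1,2,4-trimethoxybenzene, the aryl-bearing C2 is joined by an aldol addition, the adduct is oxidised to the 2-methoxy-1,3-diketone, and Ce(IV) turns the trimethoxyphenyl ring into the acylquinone.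
- The pyranone is the only ring formed. It closes when the enol oxygen on C2 adds to C8a of the quinone and the adduct aromatises to the 5,8-diol; O8 is then methylated and the benzyl groups are removed.
- Stereochemistry: the target has no stereocentre. The centres that appear in the aldol adduct and at C8a during ring closure are erased again.

Key step: step 6

Remark: the target is achiral (no stereocentre, no configurationally stable axis), so no enantiocontrol is needed; flavone numbering (O1, C2 … C8a) is used for the corresponding atoms of the open-chain and quinone intermediates as well.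

**Step 1**
Reactants: 1 1,2,4-trimethoxybenzene; 2 methoxyacetyl chloride
Product: 3 2-methoxy-1-(2,4,5-trimethoxyphenyl)ethan-1-one
Conditions: AlCl3 (1.2 equiv), CH2Cl2, −10 → 0 °C; ice/dil. HCl
Reagents that add atoms: none
Why: Friedel–Crafts acylation at C5 of 1, which is para to one methoxyl, ortho to another and unhindered, should give the 2,4,5-trimethoxyphenyl ketone, while low temperature and only a small excess of Lewis acid limit CO loss from the α-alkoxy acyl chloride and demethylation ortho to the new carbonyl.

**Step 2**
Reactants: 4 2,3-dihydroxybenzaldehyde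
Product: 5 2,3-bis(benzyloxy)benzaldehyde
Conditions: BnBr (2.3 equiv), K2CO3, DMF, rt → 60 °C
Reagents that add atoms: benzyl bromide, BrCc1ccccc1
Why: Williamson etherification of both phenols masks the catechol against the later Ce(IV) oxidation and base, and the benzyl groups can be removed at the end under neutral conditions.

**Step 3**
Reactants: 3 2-methoxy-1-(2,4,5-trimethoxyphenyl)ethan-1-one; 5 2,3-bis(benzyloxy)benzaldehyde
Product: 6 3-[2,3-bis(benzyloxy)phenyl]-3-hydroxy-2-methoxy-1-(2,4,5-trimethoxyphenyl)propan-1-one (racemic mixture of diastereomers)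
Conditions: LiHMDS (1.1 equiv), THF, −78 °C; then 5, −78 °C; AcOH quench
Reagents that add atoms: none
Why: Directed aldol addition of the lithium enolate of 3, which has a single enolisable position, to the non-enolisable aldehyde forms the C2–C3 bond; the two new stereocentres need no control because both are erased in steps 4 and 6.

**Step 4**
Reactants: 6 3-[2,3-bis(benzyloxy)phenyl]-3-hydroxy-2-methoxy-1-(2,4,5-trimethoxyphenyl)propan-1-one
Product: 7 1-[2,3-bis(benzyloxy)phenyl]-2-methoxy-3-(2,4,5-trimethoxyphenyl)propane-1,3-dione
Conditions: Dess–Martin periodinane (1.3 equiv), CH2Cl2, 0 °C → rt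
Reagents that add atoms: none
Why: Dess–Martin oxidation of a β-hydroxy ketone to the 1,3-diketone runs under near-neutral conditions that avoid retro-aldol cleavage and leave the benzyl and methyl ethers untouched.

**Step 5**
Reactants: 7 1-[2,3-bis(benzyloxy)phenyl]-2-methoxy-3-(2,4,5-trimethoxyphenyl)propane-1,3-dione
Product: 8 1-[2,3-bis(benzyloxy)phenyl]-2-methoxy-3-(4-methoxy-3,6-dioxocyclohexa-1,4-dien-1-yl)propane-1,3-dione
Conditions: (NH4)2Ce(NO3)6 (2.2 equiv), MeCN–H2O (3:1), −10 → 0 °C, short contact time; cold extractive work-up, crude quinone used at once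
Reagents that add atoms: water, O
Why: Cerium(IV) oxidative demethylation of a p-dimethoxyarene should act on the trimethoxyphenyl ring, the most easily oxidised π system, where water attacks the radical cation at the two para methoxy-bearing carbons and methanol is lost to give the p-quinone with the third methoxyl kept as a vinylogous ester; the carbonyl-deactivated B ring and the largely non-enolised 2-substituted diketone should react more slowly.

**Step 6**
Reactants: 8 1-[2,3-bis(benzyloxy)phenyl]-2-methoxy-3-(4-methoxy-3,6-dioxocyclohexa-1,4-dien-1-yl)propane-1,3-dione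
Product: 10 2-[2,3-bis(benzyloxy)phenyl]-5,8-dihydroxy-3,7-dimethoxy-4H-chromen-4-one, via oxa-Michael adduct 9 (not isolated)
Conditions: Et3N (0.1 equiv), degassed CH2Cl2 (0.01 M), −40 → 0 °C, Ar; then AcOH
Reagents that add atoms: none
Why: Proposed new method: the amine removes the acidic C3–H of the 2-methoxy-1,3-diketone and the enolate oxygen on C2 adds to the quinone CH carbon beside the acyl group (future C8a), which is β to both the C4 ketone and the C5 quinone carbonyl and α to the C8 carbonyl; adduct 9 then loses its C8a proton and aromatises to the 5,8-diol, so the quinone is reduced and the pyranone formed without any external reagent. The closest known reactions are the conjugate addition of oxygen and other heteroatom nucleophiles to C3 of 2-acyl-1,4-benzoquinones, which ends in the substituted hydroquinone, and the oxa-Michael closure of 2'-hydroxychalcones to flavanones. The pyranone ring closes in a 6-endo-trig mode. The only stereocentre that appears, C8a of 9, is formed as a racemate and disappears on aromatisation, so nothing has to be controlled. The step needs attack at C8a and not at C6, at the C5 carbonyl carbon or on a second molecule: C6 is the electron-rich end of the C8–C7(OMe)=C6 vinylogous ester and cannot be reached by the tether, addition to the C5 carbonyl gives only a reversible hemiketal whereas conjugate addition is made irreversible by aromatisation, and high dilution favours the intramolecular six-membered closure over intermolecular addition or quinone–hydroquinone electron exchange. Attack through the central carbon of the enolate is geometrically impossible within the molecule, which leaves O–C8a bond formation as the only ring closure.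

**Step 7**
Reactants: 10 2-[2,3-bis(benzyloxy)phenyl]-5,8-dihydroxy-3,7-dimethoxy-4H-chromen-4-one
Product: 11 2-[2,3-bis(benzyloxy)phenyl]-5-hydroxy-3,7,8-trimethoxy-4H-chromen-4-one
Conditions: MeI (1.1 equiv), K2CO3 (1.2 equiv), degassed acetone, rt, Ar
Reagents that add atoms: iodomethane, CI
Why: Williamson methylation should take place only at the free 8-OH because the 5-OH is held in a hydrogen bond to the C4 carbonyl and is far less acidic and nucleophilic, and the argon atmosphere keeps the hydroquinone from air oxidation in base.

**Step 8**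
Reactants: 11 2-[2,3-bis(benzyloxy)phenyl]-5-hydroxy-3,7,8-trimethoxy-4H-chromen-4-one
Product: 12 2-(2,3-dihydroxyphenyl)-5-hydroxy-3,7,8-trimethoxy-4H-chromen-4-one (5,2',3'-trihydroxy-3,7,8-trimethoxyflavone)
Conditions: H2 (1 atm), 10% Pd/C, EtOAc–MeOH, rt
Reagents that add atoms: none
Why: Catalytic hydrogenolysis cleaves the two benzyl aryl ethers, while the tetrasubstituted, cross-conjugated C2=C3 bond of the chromone and the methyl ethers are not reduced at 1 atm and room temperature.

**Compound list**
1 | 1,2,4-trimethoxybenzene | COc1ccc(OC)c(OC)c1 | starting material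
2 | methoxyacetyl chloride | COCC(=O)Cl | starting material
3 | 2-methoxy-1-(2,4,5-trimethoxyphenyl)ethan-1-one | COCC(=O)c1cc(OC)c(OC)cc1OC | intermediate
4 | 2,3-dihydroxybenzaldehyde | O=Cc1cccc(O)c1O | starting material
5 | 2,3-bis(benzyloxy)benzaldehyde | O=Cc1cccc(OCc2ccccc2)c1OCc1ccccc1 | intermediate
6 | 3-[2,3-bis(benzyloxy)phenyl]-3-hydroxy-2-methoxy-1-(2,4,5-trimethoxyphenyl)propan-1-one (racemic mixture of diastereomers) | COc1cc(OC)c(OC)cc1C(=O)C(OC)C(O)c1cccc(OCc2ccccc2)c1OCc1ccccc1 | intermediate
7 | 1-[2,3-bis(benzyloxy)phenyl]-2-methoxy-3-(2,4,5-trimethoxyphenyl)propane-1,3-dione | COc1cc(OC)c(OC)cc1C(=O)C(OC)C(=O)c1cccc(OCc2ccccc2)c1OCc1ccccc1 | intermediate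
8 | 1-[2,3-bis(benzyloxy)phenyl]-2-methoxy-3-(4-methoxy-3,6-dioxocyclohexa-1,4-dien-1-yl)propane-1,3-dione | COC1=CC(=O)C(C(=O)C(OC)C(=O)c2cccc(OCc3ccccc3)c2OCc2ccccc2)=CC1=O | intermediate
9 | 2-[2,3-bis(benzyloxy)phenyl]-5-hydroxy-3,7-dimethoxy-4H-chromene-4,8(8aH)-dione (oxa-Michael adduct, racemic at C8a) | COC1=CC(O)=C2C(=O)C(OC)=C(c3cccc(OCc4ccccc4)c3OCc3ccccc3)OC2C1=O | intermediate (not isolated)
10 | 2-[2,3-bis(benzyloxy)phenyl]-5,8-dihydroxy-3,7-dimethoxy-4H-chromen-4-one | COc1cc(O)c2c(=O)c(OC)c(-c3cccc(OCc4ccccc4)c3OCc3ccccc3)oc2c1O | intermediate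
11 | 2-[2,3-bis(benzyloxy)phenyl]-5-hydroxy-3,7,8-trimethoxy-4H-chromen-4-one | COc1cc(O)c2c(=O)c(OC)c(-c3cccc(OCc4ccccc4)c3OCc3ccccc3)oc2c1OC | intermediate
12 | 2-(2,3-dihydroxyphenyl)-5-hydroxy-3,7,8-trimethoxy-4H-chromen-4-one | COc1cc(O)c2c(=O)c(OC)c(-c3cccc(O)c3O)oc2c1OC | target

**Step count**
Total steps: 8. Longest linear sequence: 7 steps (steps 1, 3, 4, 5, 6, 7, 8).

**Steps most likely to fail**

1. Step 6 (proposed new method). The acylquinone may be consumed by electron exchange with hydroquinone already formed, or by intermolecular conjugate addition, before the enol oxygen closes the ring. The fallback uses known chemistry, sets out from aldehyde 5 and comes back at target 12.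
   - Claisen–Schmidt condensation of 5 with commercial 1-(2-hydroxy-3,4,6-trimethoxyphenyl)ethan-1-one (CC(=O)c1c(O)c(OC)c(OC)cc1OC; KOH, EtOH, rt) should give (E)-3-[2,3-bis(benzyloxy)phenyl]-1-(2-hydroxy-3,4,6-trimethoxyphenyl)prop-2-en-1-one F1.
   - Iodine-catalysed oxidative cyclisation (cat. I2, DMSO, 120 °C) should give 2-[2,3-bis(benzyloxy)phenyl]-5,7,8-trimethoxy-4H-chromen-4-one F2.
   - Epoxidation of the C2=C3 bond with dimethyldioxirane and acid-catalysed opening (acetone–CH2Cl2, 0 °C; cat. TsOH) should give 2-[2,3-bis(benzyloxy)phenyl]-3-hydroxy-5,7,8-trimethoxy-4H-chromen-4-one F3.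
   - Methylation (MeI, K2CO3, acetone) should give 2-[2,3-bis(benzyloxy)phenyl]-3,5,7,8-tetramethoxy-4H-chromen-4-one F4.
   - BCl3 (CH2Cl2, −78 → 0 °C) cleaves benzyl aryl ethers and the 5-methoxyl chelated to the C4 carbonyl, and should deliver 12 directly, so steps 7 and 8 are not needed.

2. Step 5. The acylquinone may not survive the aqueous acidic Ce(IV) medium: ring closure can start in the flask and the resulting hydroquinone is then oxidised further, or water adds next to the acyl group; oxidation of the diketone enol is a further possibility. The fallback sets out from diketone 7 and comes back at 10. Instead of intercepting 8, the oxidation is driven through 8 and 10 with excess cerium(IV) ammonium nitrate (about 4.5 equiv, MeCN–H2O, rt) to 2-[2,3-bis(benzyloxy)phenyl]-3,7-dimethoxy-4H-chromene-4,5,8-trione F5, which Ce(IV) should not oxidise further. Reduction of the quinone with sodium dithionite (EtOAc–H2O, rt) should then give 10.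

3. Step 1. The α-methoxy acylium complex may lose CO, leading to methoxymethylation of the arene, and the Lewis acid may demethylate the methoxyl ortho to the new ketone. The fallback sets out from 1 and comes back at 3. Bromination with N-bromosuccinimide (MeCN, 0 °C → rt) should give 1-bromo-2,4,5-trimethoxybenzene F6. Bromine–lithium exchange (n-BuLi, THF, −78 °C) gives (2,4,5-trimethoxyphenyl)lithium F7, which is acylated with commercial N,2-dimethoxy-N-methylacetamide (COCC(=O)N(C)OC) in a Weinreb ketone synthesis to give 3.

**Further compounds**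
F1 | step 6 | (E)-3-[2,3-bis(benzyloxy)phenyl]-1-(2-hydroxy-3,4,6-trimethoxyphenyl)prop-2-en-1-one | COc1cc(OC)c(C(=O)/C=C/c2cccc(OCc3ccccc3)c2OCc2ccccc2)c(O)c1OC
F2 | step 6 | 2-[2,3-bis(benzyloxy)phenyl]-5,7,8-trimethoxy-4H-chromen-4-one | COc1cc(OC)c2c(=O)cc(-c3cccc(OCc4ccccc4)c3OCc3ccccc3)oc2c1OC
F3 | step 6 | 2-[2,3-bis(benzyloxy)phenyl]-3-hydroxy-5,7,8-trimethoxy-4H-chromen-4-one | COc1cc(OC)c2c(=O)c(O)c(-c3cccc(OCc4ccccc4)c3OCc3ccccc3)oc2c1OC
F4 | step 6 | 2-[2,3-bis(benzyloxy)phenyl]-3,5,7,8-tetramethoxy-4H-chromen-4-one | COc1cc(OC)c2c(=O)c(OC)c(-c3cccc(OCc4ccccc4)c3OCc3ccccc3)oc2c1OC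
F5 | step 5 | 2-[2,3-bis(benzyloxy)phenyl]-3,7-dimethoxy-4H-chromene-4,5,8-trione | COC1=CC(=O)c2c(oc(-c3cccc(OCc4ccccc4)c3OCc3ccccc3)c(OC)c2=O)C1=O
F6 | step 1 | 1-bromo-2,4,5-trimethoxybenzene | COc1cc(OC)c(Br)cc1OC
F7 | step 1 | (2,4,5-trimethoxyphenyl)lithium | [Li]c1cc(OC)c(OC)cc1OC
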